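The route rests on the C12–C13 bond, which joins ring carbon C12 to C13, the carbon β to the C15 ketone, so the whole ω-chain can arrive as oct-1-en-3-one. A bromoacetal tethered to O9 of an enantiopure cyclopentenol gives a radical that closes the C7–C8 bond (5-exo) cis to O9 and relays the radical to C12, where the enone is captured on the convex face. One operation therefore forms two C–C bonds and sets C8 and C12 of the cyclopentane ring, exploiting the cis C8/C9 and trans C8/C12 relationships. The precursor is a simple cyclopent-2-enyl bromoacetal that carries neither side chain.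

Key step: step 2

Remark: atoms carry prostanoic acid numbers (C1 carboxyl, C8–C12 ring, C9 carbinol, C11 and C15 ketones); the acetal or lactol carbon C6 in 3 and 5–10 and C15 in 9, 10, 13 and 14 are carried as epimer mixtures that later steps erase, so their SMILES bear no descriptor at these atoms.

Step 1
Reactants: 1 (1S,4R)-cis-4-acetoxycyclopent-2-en-1-ol; 2 ethyl vinyl ether
Product: 3 (1R,4S)-4-(2-bromo-1-ethoxyethoxy)cyclopent-2-en-1-yl acetate
Conditions: NBS, 2 (3 equiv), CH2Cl2, −40 °C to 0 °C
Reagents that add atoms: N-bromosuccinimide, O=C1CCC(=O)N1Br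
Why: Haloetherification of an enol ether (entry to the Ueno–Stork acetal): NBS should deliver bromine to the electron-rich vinyl ether far faster than to the ring alkene, and the free hydroxyl of 1 adds at the oxygen-bearing carbon, so the tether is placed on O9 without touching C9 or C11.

Step 2
Reactants: 3 (1R,4S)-4-(2-bromo-1-ethoxyethoxy)cyclopent-2-en-1-yl acetate; 4 oct-1-en-3-one
Product: 8 (3aR,4R,5R,6aS)-2-ethoxy-4-(3-oxooctyl)hexahydro-2H-cyclopenta[b]furan-5-yl acetate, via primary alkyl radical 5 (not isolated), via bicyclic C12 radical 6 (not isolated), via alpha-keto radical 7 (not isolated)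
Conditions: Bu3SnH (1.3 equiv, syringe pump), AIBN (cat.), 4 (6 equiv), PhH (0.02 M), 80 °C
Reagents that add atoms: none
Why: Bu3Sn• abstracts bromine from 3 and primary radical 5 closes 5-exo-trig onto C8 of the ring alkene; the two-atom tether can reach only the face of O9, so the C7–C8 bond forms cis to O9 and the cis-fused bicycle 6 results, with C8 controlled by the C9 stereocentre through the tether. The relayed secondary radical at C12 is nucleophilic and adds to the unsubstituted terminus of the electron-poor enone 4 (Giese addition), forming C12–C13 on the convex β face anti to both the new C8–C7 bond and the C11 acetate, so the trans C8/C12 relationship is substrate-controlled. The electrophilic alpha-keto radical 7 should not add readily to a second enone and is reduced by Bu3SnH, which returns the chain carrier. The closest known reaction type is the Ueno–Stork haloacetal radical cyclization followed by intermolecular trapping of the cyclised radical by an enone. The step needs ring closure to outrun direct addition of 5 to 4, and addition of 6 to 4 to outrun hydrogen transfer from tin; the fast 5-exo closure of the acetal-tethered radical, a low stationary Bu3SnH concentration and the excess of 4 should secure both.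

Step 3
Reactants: 8 (3aR,4R,5R,6aS)-2-ethoxy-4-(3-oxooctyl)hexahydro-2H-cyclopenta[b]furan-5-yl acetate
Product: 9 (3aR,4R,5R,6aS)-2-ethoxy-4-(3-hydroxyoctyl)hexahydro-2H-cyclopenta[b]furan-5-ol
Conditions: LiAlH4, THF, 0 °C; aq. NaOH work-up
Reagents that add atoms: none
Why: Hydride reduction with LiAlH4 should convert the C15 ketone into the carbinol (either epimer serves, since C15 is re-oxidised in step 6) and cleave the C11 acetate, which removes every ylide-sensitive carbonyl before step 5 while the acetal is inert.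

Step 4
Reactants: 9 (3aR,4R,5R,6aS)-2-ethoxy-4-(3-hydroxyoctyl)hexahydro-2H-cyclopenta[b]furan-5-ol
Product: 10 (3aR,4R,5R,6aS)-4-(3-hydroxyoctyl)hexahydro-2H-cyclopenta[b]furan-2,5-diol
Conditions: 1.5% aq. HCl, THF, rt
Reagents that add atoms: water, O
Why: Acid-catalysed acetal hydrolysis of the reactive 2-ethoxytetrahydrofuran should release the lactol under conditions that leave the secondary carbinols and all ring stereocentres untouched.

Step 5
Reactants: 10 (3aR,4R,5R,6aS)-4-(3-hydroxyoctyl)hexahydro-2H-cyclopenta[b]furan-2,5-diol; 11 (4-carboxybutyl)triphenylphosphonium bromide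
Product: 14 (Z)-7-[(1R,2R,3R,5S)-3,5-dihydroxy-2-(3-hydroxyoctyl)cyclopentyl]hept-5-enoic acid, via phosphonium ylide 12 (not isolated), via hydroxy aldehyde 13 (not isolated)
Conditions: 11 (6 equiv), KOtBu (12 equiv), THF, 0 °C to rt; then aq. citric acid to pH 4
Reagents that add atoms: none
Why: Wittig olefination: the lactol reacts through its open form 13 with the non-stabilised carboxylate ylide 12 under kinetic control (cis-oxaphosphetane) to give the 5Z alkene and free the C9 hydroxyl, and the substrate holds no other carbonyl or base-labile group.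

Step 6
Reactants: 14 (Z)-7-[(1R,2R,3R,5S)-3,5-dihydroxy-2-(3-hydroxyoctyl)cyclopentyl]hept-5-enoic acid
Product: 16 (Z)-7-[(1R,2R,5S)-5-hydroxy-3-oxo-2-(3-oxooctyl)cyclopentyl]hept-5-enoic acid, via 15-oxo diol 15 (not isolated)
Conditions: Jones reagent (CrO3, H2SO4, H2O; 2.1 oxidising equiv), acetone, −30 °C; i-PrOH quench
Reagents that add atoms: none
Why: Chemoselective Jones oxidation: chromic acid should oxidise the unhindered acyclic C15 carbinol and the C11 carbinol (trans neighbour at C12) faster than the C9 carbinol shielded by the cis C8 chain, the same order that governs silylation of 9α,11α-diols of this family, so a measured charge at low temperature should stop at the 11,15-diketone while the acid, the Z alkene and the thermodynamically preferred trans C12 configuration are retained.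

Compound list
1 | (1S,4R)-cis-4-acetoxycyclopent-2-en-1-ol | O[C@H]1C[C@@H](OC(C)=O)C=C1 | starting material
2 | ethyl vinyl ether | C=COCC | starting material
3 | (1R,4S)-4-(2-bromo-1-ethoxyethoxy)cyclopent-2-en-1-yl acetate (both acetal epimers) | BrCC(OCC)O[C@H]1C[C@@H](OC(C)=O)C=C1 | intermediate
4 | oct-1-en-3-one | C=CC(=O)CCCCC | starting material
5 | 2-{[(1S,4R)-4-acetoxycyclopent-2-en-1-yl]oxy}-2-ethoxyethyl radical (primary alkyl radical) | [CH2]C(OCC)O[C@H]1C[C@@H](OC(C)=O)C=C1 | intermediate (not isolated)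
6 | (3aS,5S,6aS)-5-acetoxy-2-ethoxyhexahydro-2H-cyclopenta[b]furan-4-yl radical (cis-fused, radical at C12) | [CH]1[C@H](OC(C)=O)C[C@@H]2OC(OCC)C[C@H]12 | intermediate (not isolated)
7 | 1-[(3aR,4R,5R,6aS)-5-acetoxy-2-ethoxyhexahydro-2H-cyclopenta[b]furan-4-yl]-3-oxooctan-2-yl radical (alpha-keto radical) | CCCCCC(=O)[CH]C[C@H]1[C@H](OC(C)=O)C[C@@H]2OC(OCC)C[C@H]12 | intermediate (not isolated)
8 | (3aR,4R,5R,6aS)-2-ethoxy-4-(3-oxooctyl)hexahydro-2H-cyclopenta[b]furan-5-yl acetate | CCCCCC(=O)CC[C@H]1[C@H](OC(C)=O)C[C@@H]2OC(OCC)C[C@H]12 | intermediate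
9 | (3aR,4R,5R,6aS)-2-ethoxy-4-(3-hydroxyoctyl)hexahydro-2H-cyclopenta[b]furan-5-ol | CCCCCC(O)CC[C@H]1[C@H](O)C[C@@H]2OC(OCC)C[C@H]12 | intermediate
10 | (3aR,4R,5R,6aS)-4-(3-hydroxyoctyl)hexahydro-2H-cyclopenta[b]furan-2,5-diol | CCCCCC(O)CC[C@H]1[C@H](O)C[C@@H]2OC(O)C[C@H]12 | intermediate
11 | (4-carboxybutyl)triphenylphosphonium bromide | OC(=O)CCCC[P+](c1ccccc1)(c1ccccc1)c1ccccc1.[Br-] | starting material
12 | potassium 5-(triphenylphosphoranylidene)pentanoate (ylide) | [K+].[O-]C(=O)CCCC=P(c1ccccc1)(c1ccccc1)c1ccccc1 | intermediate (not isolated)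
13 | 2-[(1R,2R,3R,5S)-3,5-dihydroxy-2-(3-hydroxyoctyl)cyclopentyl]acetaldehyde (open form of 10) | CCCCCC(O)CC[C@H]1[C@H](O)C[C@H](O)[C@@H]1CC=O | intermediate (not isolated)
14 | (Z)-7-[(1R,2R,3R,5S)-3,5-dihydroxy-2-(3-hydroxyoctyl)cyclopentyl]hept-5-enoic acid | CCCCCC(O)CC[C@H]1[C@H](O)C[C@H](O)[C@@H]1C/C=C\CCCC(=O)O | intermediate
15 | (Z)-7-[(1R,2R,3R,5S)-3,5-dihydroxy-2-(3-oxooctyl)cyclopentyl]hept-5-enoic acid | CCCCCC(=O)CC[C@H]1[C@H](O)C[C@H](O)[C@@H]1C/C=C\CCCC(=O)O | intermediate (not isolated)
16 | (Z)-7-[(1R,2R,5S)-5-hydroxy-3-oxo-2-(3-oxooctyl)cyclopentyl]hept-5-enoic acid (13,14-dihydro-15-keto-PGD2) | CCCCCC(=O)CC[C@H]1C(=O)C[C@H](O)[C@@H]1C/C=C\CCCC(=O)O | target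

Total step count: 6. Longest linear sequence: 6 steps (1 to 16).

Steps most likely to fail

1. Step 6. The kinetic discrimination between the C11 and C9 carbinols may be insufficient, so that C9 is oxidised as well or C11 is left unoxidised, and the β-hydroxy ketone may dehydrate in acid. The fallback replaces selectivity by protecting groups and runs from 14 to 16. Et3SiCl and imidazole in DMF at −20 °C should silylate only the C11 and C15 hydroxyls (the silyl ester is lost in aqueous work-up) to give (Z)-7-[(1R,2R,3R,5S)-5-hydroxy-3-(triethylsilyloxy)-2-(3-(triethylsilyloxy)octyl)cyclopentyl]hept-5-enoic acid F1. TBSOTf and 2,6-lutidine, followed by a mild aqueous NaHCO3 work-up that cleaves the silyl ester, should cap O9 and give the 9-O-tert-butyldimethylsilyl 11,15-bis(triethylsilyl) ether F2. PPTS in MeOH should remove both triethylsilyl groups to give the 11,15-diol 9-silyl ether F3. Dess–Martin periodinane with NaHCO3 in CH2Cl2 should oxidise both free carbinols to the 11,15-diketone 9-silyl ether F4. HF·pyridine in MeCN at 0 °C should then free the C9 hydroxyl and rejoin the route at 16.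

2. Step 2. Hydrogen transfer from tin to radical 6 may occur before the enone is met, and 4 may telomerise or polymerise under the radical conditions. The fallback is a tin-hydride-free addition–fragmentation and runs from 3 to 8. (E)-1,2-Bis(tributylstannyl)ethene and hexanoyl chloride with AlCl3 should give (E)-1-(tributylstannyl)oct-1-en-3-one F5. Heating 3 with F5 and AIBN in PhH should give, by the same 5-exo closure, addition of the C12 radical and loss of Bu3Sn•, (3aR,4R,5R,6aS)-2-ethoxy-4-[(E)-3-oxooct-1-en-1-yl]hexahydro-2H-cyclopenta[b]furan-5-yl acetate F6. Hydrogenation of the enone double bond (H2, Pd/C, EtOAc) should then give 8.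

3. Step 5. Z selectivity may erode and conversion of the polyhydroxylated lactol may stall under the large excess of basic ylide. The fallback sets the alkene geometry by catalyst control and runs from 10 to 14. Methylenation of 10 with Ph3P=CH2 (from methyltriphenylphosphonium bromide and KOtBu) should give (1S,3R,4R,5R)-4-(3-hydroxyoctyl)-5-(prop-2-en-1-yl)cyclopentane-1,3-diol F7. Z-selective cross-metathesis with methyl hex-5-enoate, using a cyclometalated Z-selective Grubbs ruthenium catalyst, should give methyl (Z)-7-[(1R,2R,3R,5S)-3,5-dihydroxy-2-(3-hydroxyoctyl)cyclopentyl]hept-5-enoate F8. LiOH in aqueous THF should then give 14.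

Further compounds
F1 | step 6 | (Z)-7-[(1R,2R,3R,5S)-5-hydroxy-3-(triethylsilyloxy)-2-(3-(triethylsilyloxy)octyl)cyclopentyl]hept-5-enoic acid | CCCCCC(O[Si](CC)(CC)CC)CC[C@H]1[C@H](O[Si](CC)(CC)CC)C[C@H](O)[C@@H]1C/C=C\CCCC(=O)O
F2 | step 6 | (Z)-7-[(1R,2R,3R,5S)-5-(tert-butyldimethylsilyloxy)-3-(triethylsilyloxy)-2-(3-(triethylsilyloxy)octyl)cyclopentyl]hept-5-enoic acid | CCCCCC(O[Si](CC)(CC)CC)CC[C@H]1[C@H](O[Si](CC)(CC)CC)C[C@H](O[Si](C)(C)C(C)(C)C)[C@@H]1C/C=C\CCCC(=O)O
F3 | step 6 | (Z)-7-[(1R,2R,3R,5S)-5-(tert-butyldimethylsilyloxy)-3-hydroxy-2-(3-hydroxyoctyl)cyclopentyl]hept-5-enoic acid | CCCCCC(O)CC[C@H]1[C@H](O)C[C@H](O[Si](C)(C)C(C)(C)C)[C@@H]1C/C=C\CCCC(=O)O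
F4 | step 6 | (Z)-7-[(1R,2R,5S)-5-(tert-butyldimethylsilyloxy)-3-oxo-2-(3-oxooctyl)cyclopentyl]hept-5-enoic acid | CCCCCC(=O)CC[C@H]1C(=O)C[C@H](O[Si](C)(C)C(C)(C)C)[C@@H]1C/C=C\CCCC(=O)O
F5 | step 2 | (E)-1-(tributylstannyl)oct-1-en-3-one | CCCCCC(=O)/C=C/[Sn](CCCC)(CCCC)CCCC
F6 | step 2 | (3aR,4R,5R,6aS)-2-ethoxy-4-[(E)-3-oxooct-1-en-1-yl]hexahydro-2H-cyclopenta[b]furan-5-yl acetate | CCCCCC(=O)/C=C/[C@H]1[C@H](OC(C)=O)C[C@@H]2OC(OCC)C[C@H]12
F7 | step 5 | (1S,3R,4R,5R)-4-(3-hydroxyoctyl)-5-(prop-2-en-1-yl)cyclopentane-1,3-diol | CCCCCC(O)CC[C@H]1[C@H](O)C[C@H](O)[C@@H]1CC=C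
F8 | step 5 | methyl (Z)-7-[(1R,2R,3R,5S)-3,5-dihydroxy-2-(3-hydroxyoctyl)cyclopentyl]hept-5-enoate | CCCCCC(O)CC[C@H]1[C@H](O)C[C@H](O)[C@@H]1C/C=C\CCCC(=O)OC
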